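**Plan**

- Numbering (briarane): ring A = C1, C10–C14 with C11=C20H2; ten-membered ring = C1–C10 with C5=C16H2; γ-lactone = C7, C8, C17 (C18 methyl), C19, O.
- Retrosynthetic cuts: C3=C4 and C5=C16 (ene–yne metathesis with ethylene); O–C7 and C6–Cl (chlorolactonization of a C6=C7 alkene); C8–C17; C7–C8; C2–C3; last the two ring A bonds C11–C12 and C1–C14.
- Enabling feature: in ring A, C14 is 1,3 to C2 through quaternary C1 and 1,4 to C11. C12–C13–C14 is therefore an acryloyl unit: a C1 lactone enolate acylates it (C1–C14) and a C11 nitronate attacks it at C12 (C11–C12). The butanolide O9–C9–C10–C1–C2, which ties the future C9 oxygen to C2, is the temporary ring that carries both nucleophiles.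
- Forward order: butanolide → ring A in one annulation → 12,14-diol and 11(20)-methylene → lactone opening to the C2 and C9 arms and all four acetates → γ-lactone with the C6 chloride → ten-membered ring last.
- Stereochemistry: C9 is bought with (S)-5-(hydroxymethyl)furan-2(5H)-one; C10, C1, C14, C12, C2, C8, C7, C6 and C17 are relayed from it by substrate control (the C11 epimers are irrelevant because C11 becomes sp2).

Key step: step 4

Assumption: (E)-1,2-diiodoethene, tert-butyl 2-bromopropanoate and butenolide 1 are taken as commercial; the briarane locants above are used in all names.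

**Route**

Step 1
Reactants: 1 (S)-5-(hydroxymethyl)furan-2(5H)-one
Product: 2 (S)-5-[(tert-butyldiphenylsilyloxy)methyl]furan-2(5H)-one
Conditions: t-BuPh2SiCl, imidazole, DMF, 0 °C to rt
Reagents that add atoms: tert-butyldiphenylsilyl chloride CC(C)(C)[Si](Cl)(c1ccccc1)c1ccccc1
Why: Silyl ether formation at the primary alcohol; no stereocenter is touched.

Step 2
Reactants: 2 (S)-5-[(tert-butyldiphenylsilyloxy)methyl]furan-2(5H)-one; 3 nitromethane
Product: 4 (4R,5S)-5-[(tert-butyldiphenylsilyloxy)methyl]-4-(nitromethyl)dihydrofuran-2(3H)-one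
Conditions: DBU (0.2 equiv), MeNO2 (5 equiv), THF, 0 °C
Reagents that add atoms: none
Why: Nitro-Michael addition to the butenolide should occur anti to the C9 silyloxymethyl group, which sets C10 trans to C9 by substrate control.

Step 3
Reactants: 4 (4R,5S)-5-[(tert-butyldiphenylsilyloxy)methyl]-4-(nitromethyl)dihydrofuran-2(3H)-one
Product: 5 (3S,4R,5S)-5-[(tert-butyldiphenylsilyloxy)methyl]-3-methyl-4-(nitromethyl)dihydrofuran-2(3H)-one
Conditions: LiN(i-Pr)2 (2.2 equiv), THF–DMPU, −78 °C; MeI (1.05 equiv), −78 °C
Reagents that add atoms: iodomethane CI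
Why: Enolate alkylation of the nitronate/lactone-enolate dianion at the more nucleophilic enolate carbon installs C15 anti to the C10 arm; the C1 configuration is provisional because C1 is enolized again in step 4.

Step 4
Reactants: 5 (3S,4R,5S)-5-[(tert-butyldiphenylsilyloxy)methyl]-3-methyl-4-(nitromethyl)dihydrofuran-2(3H)-one; 6 acryloyl chloride
Product: 8 trans-fused nitro keto lactone, via acryloyl lactone nitronate 7 (not isolated)
Conditions: LiN(i-Pr)2 (2.2 equiv), THF–DMPU, −78 °C; acryloyl chloride (1.05 equiv), −78 to 0 °C; aq. NH4Cl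
Reagents that add atoms: none
Why: Proposed new method: LiN(i-Pr)2 turns 5 into a nitronate/lactone-enolate dianion, the far more nucleophilic lactone enolate is C-acylated by acryloyl chloride (C1–C14) to give the 2-acyl lactone 7, and the tethered C11 nitronate then adds to C12 of the new vinyl ketone (C11–C12). The closest known reactions are the C-acylation of lithium ester enolates with acid chlorides, the intramolecular nitro-Michael addition, and the α,α′-annulation of enamines with acryloyl chloride, which makes the same two kinds of bond in one pot. Ring A closes in the 6-endo-trig mode, and the C13=C14 enolate so formed is quenched by the acidic C11–H, so the product rests as its nitronate and the ring closure is driven forward. The quaternary center C1 is set in the acylation, which should take place on the lactone face anti to the C10 nitromethyl arm (the usual anti selectivity of β-substituted butanolide enolates); ring A is therefore trans-fused to the temporary lactone with the C15 methyl β and H-10 α, while C11 forms as an epimer mixture that does not matter. The step needs C- over O-acylation and enolate over nitronate selectivity; the nucleophilicity gap between the ester enolate and the delocalized nitronate, one equivalent of acid chloride and −78 °C should secure both.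

Step 5
Reactants: 8 trans-fused nitro keto lactone
Product: 9 14α-hydroxy nitro lactone
Conditions: LiBH(s-Bu)3 (2.2 equiv), THF, −78 °C
Reagents that add atoms: none
Why: Ketone reduction with a bulky trialkylborohydride should proceed by equatorial attack on the chair of trans-fused ring A and give the axial 14α-alcohol, anti to the axial C15 methyl and cis to H-10.

Step 6
Reactants: 9 14α-hydroxy nitro lactone
Product: 10 14α-hydroxy 11-keto lactone
Conditions: NaOMe (1.1 equiv), MeOH–CH2Cl2, 0 °C; O3, −78 °C
Reagents that add atoms: ozone [O-][O+]=O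
Why: Nef reaction in its oxidative form (ozonolysis of the nitronate) unmasks the C11 ketone at low temperature, which should leave the epimerizable C10 center untouched.

Step 7
Reactants: 10 14α-hydroxy 11-keto lactone
Product: 11 14α-hydroxy 11(20)-methylene lactone
Conditions: Zn, CH2Br2, TiCl4, THF–CH2Cl2, 0 °C to rt
Reagents that add atoms: dibromomethane BrCBr
Why: Lombardo–Takai methylenation is non-basic, so the C11=C20 methylene should form without epimerization at C10 and without attack on the lactone carbonyl.

Step 8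
Reactants: 11 14α-hydroxy 11(20)-methylene lactone
Product: 12 12α,14α-dihydroxy 11(20)-methylene lactone
Conditions: SeO2 (0.3 equiv), t-BuOOH, CH2Cl2, rt
Reagents that add atoms: tert-butyl hydroperoxide CC(C)(C)OO
Why: SeO2 allylic oxidation (ene reaction, then [2,3]-sigmatropic shift) should take the ring CH2 (C12) in preference to the tertiary C10 and deliver oxygen axially, giving the 12α-alcohol cis to the 14α-hydroxyl.

Step 9
Reactants: 12 12α,14α-dihydroxy 11(20)-methylene lactone
Product: 13 lactol
Conditions: i-Bu2AlH (3.5 equiv), CH2Cl2, −78 °C; aq. potassium sodium tartrate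
Reagents that add atoms: none
Why: Partial reduction of the γ-lactone to the lactol at low temperature, with the two free hydroxyls carried as aluminium alkoxides.

Step 10
Reactants: 13 lactol; 14 vinylmagnesium bromide
Product: 15 tetraol
Conditions: CH2=CHMgBr (6 equiv), THF, −78 to 0 °C
Reagents that add atoms: none
Why: Grignard addition to the open hydroxy aldehyde form under Cram chelate control: magnesium bridges the C2 carbonyl oxygen and the C14 alkoxide, and the vinyl group should add from the face of the C15 methyl, which sets C2.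

Step 11
Reactants: 15 tetraol
Product: 16 tetraacetate silyl ether
Conditions: Ac2O, DMAP (cat.), pyridine, 40 °C
Reagents that add atoms: acetic anhydride CC(=O)OC(C)=O
Why: Exhaustive DMAP-catalysed acetylation of the four secondary hydroxyls installs all four acetates of the target at once.

Step 12
Reactants: 16 tetraacetate silyl ether
Product: 17 tetraacetate C8 alcohol
Conditions: HF·pyridine, pyridine–THF, 0 °C to rt
Reagents that add atoms: none
Why: Fluoride cleavage of the primary silyl ether under buffered acidic conditions, which should avoid acetyl migration from O9 to O8.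

Step 13
Reactants: 17 tetraacetate C8 alcohol
Product: 18 tetraacetate C8 aldehyde
Conditions: Dess–Martin periodinane, NaHCO3, CH2Cl2, 0 °C
Reagents that add atoms: none
Why: Dess–Martin oxidation gives the α-acetoxy aldehyde under buffered conditions that should not epimerize C9.

Step 14
Reactants: 19 (E)-1,2-diiodoethene; 20 ethynyltrimethylsilane
Product: 21 (E)-1-iodo-4-(trimethylsilyl)but-1-en-3-yne
Conditions: Pd(PPh3)4 (cat.), CuI (cat.), Et3N, THF, rt; 19 in threefold excess
Reagents that add atoms: none
Why: Sonogashira coupling at one C–I bond of the diiodide used in excess, with retention of the E geometry.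

Step 15
Reactants: 18 tetraacetate C8 aldehyde; 21 (E)-1-iodo-4-(trimethylsilyl)but-1-en-3-yne
Product: 22 enynyl carbinol
Conditions: CrCl2 (4 equiv), NiCl2 (1 mol %), DMSO–THF, rt
Reagents that add atoms: none
Why: Nozaki–Hiyama–Kishi addition tolerates the four acetates and keeps the E alkene; the new carbinol center at C8 is removed in step 16.

Step 16
Reactants: 22 enynyl carbinol
Product: 23 (E)-enynone
Conditions: Dess–Martin periodinane, NaHCO3, CH2Cl2, rt
Reagents that add atoms: none
Why: Dess–Martin oxidation of the secondary allylic alcohol gives the cross-conjugated C8 ketone without base.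

Step 17
Reactants: 23 (E)-enynone; 24 tert-butyl 2-bromopropanoate
Product: 25 tertiary alcohol tert-butyl ester
Conditions: Zn dust (activated with Me3SiCl), THF, 0 °C to rt
Reagents that add atoms: none
Why: Reformatsky reaction: the zinc enolate should add 1,2 to the ketone anti to the C9 acetoxy group (polar Felkin–Anh model), which sets the tertiary carbinol C8; C17 forms as a mixture that is corrected in step 18.

Step 18
Reactants: 25 tertiary alcohol tert-butyl ester
Product: 26 chloro lactone silyl alkyne
Conditions: N-chlorosuccinimide, Ph3P=S (10 mol %), CH2Cl2, −20 °C; then DBU (0.2 equiv), 0 °C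
Reagents that add atoms: N-chlorosuccinimide O=C1CCC(=O)N1Cl
Why: Chlorolactonization (halolactonization with loss of the tert-butyl group as isobutene) should add the ester oxygen at C7 (5-exo) and chlorine at C6 anti across the E alkene, on the face that puts the C6 arm cis to the C8 hydroxyl (hydroxyl-directed kinetic halolactonization), which sets C7 and C6; DBU then equilibrates C17 to the more stable lactone with the methyl anti to C9.

Step 19
Reactants: 26 chloro lactone silyl alkyne
Product: 27 chloro lactone terminal alkyne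
Conditions: Bu4NF, AcOH, THF, 0 °C
Reagents that add atoms: none
Why: Fluoride-induced protodesilylation of the alkynylsilane, buffered with acetic acid to spare the acetates and the propargylic chloride.

Step 20
Reactants: 27 chloro lactone terminal alkyne; 28 ethylene
Product: 30 CNP0164748.1, via triene 29 (not isolated)
Conditions: second-generation Grubbs catalyst (20 mol %), ethylene (1 atm), CH2Cl2, 40 °C; then argon purge, toluene (1 mM), 80 °C
Reagents that add atoms: none
Why: Ene–yne cross metathesis with ethylene turns the terminal alkyne into the 2-substituted butadiene (C16 comes from ethylene), and ring-closing metathesis between the C4 and C3 vinyl groups then closes the ten-membered ring, whose strain is expected to favour the Z alkene.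

**Compound list**

1 | (S)-5-(hydroxymethyl)furan-2(5H)-one | OC[C@H]1OC(=O)C=C1 | starting material
2 | (S)-5-[(tert-butyldiphenylsilyloxy)methyl]furan-2(5H)-one | CC(C)(C)[Si](OC[C@H]1OC(=O)C=C1)(c1ccccc1)c1ccccc1 | intermediate
3 | nitromethane | C[N+](=O)[O-] | starting material
4 | (4R,5S)-5-[(tert-butyldiphenylsilyloxy)methyl]-4-(nitromethyl)dihydrofuran-2(3H)-one (4,5-trans) | [O-][N+](=O)C[C@@H]1[C@H](OC(=O)C1)CO[Si](c1ccccc1)(c1ccccc1)C(C)(C)C | intermediate
5 | (3S,4R,5S)-5-[(tert-butyldiphenylsilyloxy)methyl]-3-methyl-4-(nitromethyl)dihydrofuran-2(3H)-one (all-trans) | [O-][N+](=O)C[C@@H]1[C@H](OC(=O)[C@H]1C)CO[Si](c1ccccc1)(c1ccccc1)C(C)(C)C | intermediate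
6 | acryloyl chloride | C=CC(=O)Cl | starting material
7 | acryloyl lactone nitronate: 3-acryloyl-3-methyl-4-(nitromethyl) lactone, acryloyl group anti to the nitromethyl arm, present as its lithium nitronate (drawn in the neutral nitro form) | [O-][N+](=O)C[C@@H]1[C@H](OC(=O)[C@@]1(C)C(=O)C=C)CO[Si](c1ccccc1)(c1ccccc1)C(C)(C)C | intermediate
8 | trans-fused nitro keto lactone: 3-[(tert-butyldiphenylsilyloxy)methyl]-7a-methyl-4-nitrohexahydroisobenzofuran-1,7-dione; ring A fused to the butanolide at C1–C10, C14 ketone, C15 methyl β, H-10 α, C9 as in 1, C11 epimers | [O-][N+](=O)C1[C@@H]2[C@H](OC(=O)[C@@]2(C)C(=O)CC1)CO[Si](c1ccccc1)(c1ccccc1)C(C)(C)C | intermediate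
9 | 14α-hydroxy nitro lactone: as 8 with an axial 14α-hydroxyl (cis to H-10, anti to C15) | [O-][N+](=O)C1[C@@H]2[C@H](OC(=O)[C@@]2(C)[C@@H](O)CC1)CO[Si](c1ccccc1)(c1ccccc1)C(C)(C)C | intermediate
10 | 14α-hydroxy 11-keto lactone | O=C1[C@@H]2[C@H](OC(=O)[C@@]2(C)[C@@H](O)CC1)CO[Si](c1ccccc1)(c1ccccc1)C(C)(C)C | intermediate
11 | 14α-hydroxy 11(20)-methylene lactone | C=C1[C@@H]2[C@H](OC(=O)[C@@]2(C)[C@@H](O)CC1)CO[Si](c1ccccc1)(c1ccccc1)C(C)(C)C | intermediate
12 | 12α,14α-dihydroxy 11(20)-methylene lactone (cis-diaxial diol on ring A) | C=C1[C@@H]2[C@H](OC(=O)[C@@]2(C)[C@@H](O)C[C@H]1O)CO[Si](c1ccccc1)(c1ccccc1)C(C)(C)C | intermediate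
13 | lactol: C2 hemiacetal of 12 (anomer mixture) | C=C1[C@@H]2[C@H](OC(O)[C@@]2(C)[C@@H](O)C[C@H]1O)CO[Si](c1ccccc1)(c1ccccc1)C(C)(C)C | intermediate
14 | vinylmagnesium bromide | C=C[Mg]Br | starting material
15 | tetraol: ring A with 12α- and 14α-hydroxyls and the 11(20)-methylene; C1 carries the β-methyl and CH(OH)CH=CH2 (C2, C3); C10 carries CH(OH)CH2OSi(t-Bu)Ph2 (C9, C8); C1, C2, C9, C10, C12, C14 as in the target | C=C1[C@H]([C@H](O)CO[Si](c2ccccc2)(c2ccccc2)C(C)(C)C)[C@@](C)([C@@H](O)C=C)[C@@H](O)C[C@H]1O | intermediate
16 | tetraacetate silyl ether: 2,9,12,14-tetraacetate of 15 | C=C1[C@H]([C@H](OC(C)=O)CO[Si](c2ccccc2)(c2ccccc2)C(C)(C)C)[C@@](C)([C@@H](OC(C)=O)C=C)[C@@H](OC(C)=O)C[C@H]1OC(C)=O | intermediate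
17 | tetraacetate C8 alcohol | C=C1[C@H]([C@H](OC(C)=O)CO)[C@@](C)([C@@H](OC(C)=O)C=C)[C@@H](OC(C)=O)C[C@H]1OC(C)=O | intermediate
18 | tetraacetate C8 aldehyde | C=C1[C@H]([C@H](OC(C)=O)C=O)[C@@](C)([C@@H](OC(C)=O)C=C)[C@@H](OC(C)=O)C[C@H]1OC(C)=O | intermediate
19 | (E)-1,2-diiodoethene | I/C=C/I | starting material
20 | ethynyltrimethylsilane | C#C[Si](C)(C)C | starting material
21 | (E)-1-iodo-4-(trimethylsilyl)but-1-en-3-yne | I/C=C/C#C[Si](C)(C)C | intermediate
22 | enynyl carbinol: 18 with C8 as CH(OH) bearing the (E)-4-(trimethylsilyl)but-1-en-3-ynyl group (C7=C6, C5≡C4); C8 epimers | C=C1[C@H]([C@H](OC(C)=O)C(O)/C=C/C#C[Si](C)(C)C)[C@@](C)([C@@H](OC(C)=O)C=C)[C@@H](OC(C)=O)C[C@H]1OC(C)=O | intermediate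
23 | (E)-enynone: C8 ketone of 22 | C=C1[C@H]([C@H](OC(C)=O)C(=O)/C=C/C#C[Si](C)(C)C)[C@@](C)([C@@H](OC(C)=O)C=C)[C@@H](OC(C)=O)C[C@H]1OC(C)=O | intermediate
24 | tert-butyl 2-bromopropanoate | CC(Br)C(=O)OC(C)(C)C | starting material
25 | tertiary alcohol tert-butyl ester: C8 carries OH (as in the target), the (E)-enynyl group and CH(CH3)CO2t-Bu (C17, C18, C19); C17 epimers | C=C1[C@H]([C@H](OC(C)=O)[C@@](O)(/C=C/C#C[Si](C)(C)C)C(C)C(=O)OC(C)(C)C)[C@@](C)([C@@H](OC(C)=O)C=C)[C@@H](OC(C)=O)C[C@H]1OC(C)=O | intermediate
26 | chloro lactone silyl alkyne: γ-lactone C7–C8–C17–C19–O with 8-OH, 17-methyl, C6 chloride and a C5≡C4–SiMe3 alkyne; C6, C7, C8, C17 as in the target | C=C1[C@H]([C@H](OC(C)=O)[C@]2(O)[C@@H](C)C(=O)O[C@H]2[C@@H](Cl)C#C[Si](C)(C)C)[C@@](C)([C@@H](OC(C)=O)C=C)[C@@H](OC(C)=O)C[C@H]1OC(C)=O | intermediate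
27 | chloro lactone terminal alkyne | C=C1[C@H]([C@H](OC(C)=O)[C@]2(O)[C@@H](C)C(=O)O[C@H]2[C@@H](Cl)C#C)[C@@](C)([C@@H](OC(C)=O)C=C)[C@@H](OC(C)=O)C[C@H]1OC(C)=O | intermediate
28 | ethylene | C=C | starting material
29 | triene: 27 with the alkyne converted into the buta-1,3-dien-2-yl group (C5=C16H2, C4H=CH2) | C=C1[C@H]([C@H](OC(C)=O)[C@]2(O)[C@@H](C)C(=O)O[C@H]2[C@@H](Cl)C(=C)C=C)[C@@](C)([C@@H](OC(C)=O)C=C)[C@@H](OC(C)=O)C[C@H]1OC(C)=O | intermediate
30 | CNP0164748.1: 2,9,12,14-tetraacetoxy-6-chloro-8-hydroxy briarane 3Z,5(16),11(20)-triene γ-lactone | C=C1[C@@H]2[C@H](OC(C)=O)[C@]3(O)[C@@H](C)C(=O)O[C@H]3[C@@H](Cl)C(=C)/C=C\[C@H](OC(C)=O)[C@@]2(C)[C@@H](OC(C)=O)C[C@H]1OC(C)=O | target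

**Count and risks**

Total step count: 20. Longest linear sequence: 19 steps (steps 1–13 and 15–20); step 14 is a one-step side branch.

Steps most likely to fail:

1. Step 4 (Proposed new method). What may go wrong: O-acylation of the hindered, fully substituted lactone enolate, acylation of the nitronate, or anionic polymerization of the acryloyl unit before ring closure. Fallback with known reactions: from 5, the same dianion is treated with acrolein at −78 °C, where the lactone enolate should add 1,2 (aldol addition, anti to the nitromethyl arm) to give the allylic alcohol F1. Dess–Martin oxidation of F1 gives the vinyl ketone 7 as an isolated compound, and DBU (0.1 equiv, CH2Cl2, 0 °C) should close ring A by 6-endo nitro-Michael addition. The sequence comes back to the route at 8.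

2. Step 20. What may go wrong: closure of the strained ten-membered ring to the E alkene at C3=C4 instead of the Z alkene. Fallback: from 27, the metathesis is run to the ring-closed (3E)-diene F4, and the geometry is then corrected in a separate photochemical step, a triplet-sensitized E-to-Z isomerization of the 1,3-diene (thioxanthone, 405 nm, CH2Cl2). This comes back to the route at 30.

3. Step 18. What may go wrong: attack of the chlorinating agent on the 11(20)-methylene or the C3 vinyl group instead of the enyne alkene, or 6-endo closure at the propargylic carbon C6. Fallback: from 25, hydroxyl-directed epoxidation (VO(acac)2, t-BuOOH, CH2Cl2), which only the tertiary allylic C8 alcohol can direct, gives the epoxide F2. Opening of F2 at the propargylic C6 with inversion (Ti(Oi-Pr)4, Et2NH2Cl) gives the chlorohydrin F3. Acid-catalysed lactonization of F3 (camphorsulfonic acid, CH2Cl2) with loss of the tert-butyl group, followed by the same DBU equilibration at C17, comes back to the route at 26.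

Further compounds
F1 | step 4 | aldol adduct: 3-(1-hydroxyprop-2-enyl)-3-methyl-4-(nitromethyl) lactone, hydroxyallyl group anti to the nitromethyl arm, carbinol epimers | [O-][N+](=O)C[C@@H]1[C@H](OC(=O)[C@@]1(C)C(O)C=C)CO[Si](c1ccccc1)(c1ccccc1)C(C)(C)C
F2 | step 18 | trans-6,7-epoxide of 25 | C=C1[C@H]([C@H](OC(C)=O)[C@@](O)([C@H]2O[C@@H]2C#C[Si](C)(C)C)C(C)C(=O)OC(C)(C)C)[C@@](C)([C@@H](OC(C)=O)C=C)[C@@H](OC(C)=O)C[C@H]1OC(C)=O
F3 | step 18 | 6-chloro-7,8-dihydroxy tert-butyl ester (chlorohydrin from F2) | C=C1[C@H]([C@H](OC(C)=O)[C@@](O)([C@@H](O)[C@@H](Cl)C#C[Si](C)(C)C)C(C)C(=O)OC(C)(C)C)[C@@](C)([C@@H](OC(C)=O)C=C)[C@@H](OC(C)=O)C[C@H]1OC(C)=O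
F4 | step 20 | (3E)-isomer of 30 | C=C1[C@@H]2[C@H](OC(C)=O)[C@]3(O)[C@@H](C)C(=O)O[C@H]3[C@@H](Cl)C(=C)/C=C/[C@H](OC(C)=O)[C@@]2(C)[C@@H](OC(C)=O)C[C@H]1OC(C)=O
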